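The data are simulated with constants of no real substance, noise included.

Start from the leftover. At 26 min the summer run holds 0.2000 M of G from 0.400 M of Z, so 0.200 M of that charge is not G. Z is the limiting reagent, so keep the books as shares of the charge.

| flask | Z | time |
|---|---|---|
| summer | 0.400 M |  |
| noon | 0.160 M |  |
| spring | 0.600 M |  |
| midnight | 1.20 M | 26 min |

- summer run (time / min: [G] / M): 3.7: 0.0611; 7.4: 0.1052; 11: 0.1385; 15: 0.1668; 19: 0.1845; 22: 0.1927; 26: 0.2000
- noon run (time / min: [G] / M): 3.7: 0.0198; 7.4: 0.0374; 11: 0.0497; 15: 0.0572; 19: 0.0643; 22: 0.0663; 26: 0.0681
- spring run (time / min: [G] / M): 3.7: 0.0942; 7.4: 0.1661; 11: 0.2189; 15: 0.2610; 19: 0.2895; 22: 0.3017; 26: 0.3126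

(readings scatter by 0.001 M)

- the exponent of [Z] in the starting rate at the charge of the summer run (at the point where two percent of the Z have become G) (one fixed amount of G, the same in the runs compared)
- G in the midnight run at 26 min, as a share of the Z charged

- Overall: Z -> G.
- Constant volume, constant temperature.
- Bound and free are read together.
- An order is taken over about fifteen percent of the charge, up and down.

Enter the last reading of each run as G over charge: noon 42.6%, summer 50.0%, spring 52.1%. The spring share is higher than the noon share, so the G entry is no fixed fraction of the charge.

Write the share as a ceiling times charge over charge plus h. Call h the half-share charge: the charge of Z at which the share at 26 min stands at half its ceiling. The noon and spring entries give, as readings, h = 0.0532 M and a ceiling of 56.7%. Test it on the unused summer entry: it returns 50.0% against the 50.0% read.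

G at that time then goes as charge squared over charge plus h, so its exponent is one plus h over charge plus h. Assume the starting rate follows the same form. My reckoning gives 1.12 at the summer charge. For the midnight run at 26 min it closes the books at 54.3% as G and 45.7% as not G.

The forecast gives an exponent of 1.1 and a midnight share of 53%, the share “assuming first-order behaviour persists”. My midnight share differs from the forecast's by 1.3 percentage points.

The midnight run gives 55.4% of its charge as G at 26 min, and the exponent at the summer charge comes out at 1.1.

    2 Z ⇌ Z2, settled at all times (25.20 L mol⁻¹)
    Z2 → G + Z (0.1176 min⁻¹)
    G → Jy (0.01290 min⁻¹)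
    Z → Xi (0.03738 min⁻¹)

At one fixed amount of G, the spring run forms G at 0.029 M min⁻¹ and the summer run at 0.018 M min⁻¹, a ratio of 1.6. Put the half-share charge to work on that pair: the charge ratio squared, times summer charge plus h over spring charge plus h, gives 1.56.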